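## The problem

The target is a trans-2,3-diaryl-2,3-dihydrobenzofuran (numbering O1, C2, C3, C3a, C4–C7, C7a): C2 carries a 3,4-dihydroxyphenyl ring, C3 a 3,5-dihydroxyphenyl ring, C4 a hydroxyl and C6 an (E)-4-hydroxy-3-methoxystyryl group. Its benzo ring is a 5-styrylresorcinol bonded to C3 through C3a, the carbon between its two oxygens (O1 on C7a, OH on C4); substitution or radical coupling on a free 5-substituted resorcinol does not reliably choose this position, so the connectivity must be built in. There are two adjacent stereocentres, C2 (S) and C3 (S), trans; C3 is a methine bearing two aryl rings and C2, with no heteroatom to hold on to, and is the hard one. C2 is an O-benzylic carbon para to a catechol oxygen and can open to a p-quinone methide; it is therefore labile and under equilibration only follows C3 (trans), so C3 must be right from the start and a cis isomer must be removed, never equilibrated. Of six phenolic oxygens only one is methylated, which rules out a Lewis-acid demethylation end-game; the E-stilbene, the catechol and the benzylic aryl ether exclude hydrogenolysis, strong acid and oxidants late in the route. The feature that opens the key step: before the furan ring is closed, the ring C3a–C4–C5–C6–C7–C7a is locally C2-symmetric about the C3a···C6 axis, so O1 and O4 are equivalent. A 2,6-dioxygenated benzaldehyde whose formyl carbon is the future C3 thus needs no differentiation of its oxygens (whichever becomes the carbonyl of an o-quinone methide ends as O1, the other as O4), and C2, bonded to O1, C3, H and an aryl ring, is exactly the carbon of an ArCH unit that a sulfonium benzylide delivers.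

## Retrosynthesis

**22 ⇒ 21.** No skeletal bond is cut, only four O–Si and two O–C(=O) bonds. Silyl ethers on the two rings that come from organometallic reagents and tert-butyl carbonates on the stilbene half all fall in one base methanolysis that leaves ArOMe, the stilbene and the stereocentres alone. Benzyl ethers (hydrogenolysis) or methyl ethers (BBr3) would not allow this. The forward step must avoid air oxidation of the catechol.

**21 ⇒ 6 + 15 + 14.** Three bonds are cut at once: C3–aryl (to the 3,5-dioxygenated ring), C3–C2 and C2–O1. Cutting only C2–O1 leaves the C3 stereocentre as a separate problem. Cutting C3–C3a asks a resorcinol to react at the carbon between its oxygens. Here C3 is the formyl carbon of 6, the aryl group comes from Grignard reagent 15, and the ArCH unit (C2) comes from the chiral sulfonium salt 14 through its ylide. 21 holds the heterocycle and both stereocentres; 6 is a flat, achiral aldehyde and 15 and 14 are monoaryl reagents. The forward reaction must add the Grignard reagent to the aldehyde only, turn the alkoxide into an o-quinone methide by transfer of one of the two equivalent Boc groups, and trap it with the ylide faster than it oligomerises, with reagent control at C2 and trans selectivity at C3.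

**6 ⇒ 5 ⇒ 2 + 4.** Two O–Boc bonds, then the aryl–vinyl bond of the stilbene (Mizoroki–Heck). An olefination would need a phosphorus group on a ring that already carries the formyl group, and lithiation in the presence of a stilbene risks carbolithiation. The Heck partners are each one step from commodity chemicals. The forward reaction must give the E-β-arylation product.

**2 ⇒ 1 and 4 ⇒ 3.** One O–S bond and one O–C bond. The symmetric triol 1 already has the future C3 (CHO) between the future O1 and O4, and its para oxygen is the handle for the styryl group. The demand is site selectivity for the para hydroxyl.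

**14 ⇒ 12 + 13; 12 ⇒ 11 ⇒ 10 ⇒ 9; 15 ⇒ 8 ⇒ 7.** S–C bond (S-alkylation of sulfide 13), C–Br, C=O reduction, O–Si bonds; C–Mg and O–Si bonds. All are routine, and the sulfide is returned in the key step.

## Roads not taken

**Alternative 1:** (the obvious one) Cut C3–C3a and C2–O1 as in biosynthesis. One-electron oxidation (FeCl3, Ag2O or peroxidase) of piceatannol A1 and isorhapontigenin A2 would couple C8 of A1 to the resorcinol carbon between the oxygens of A2, and the p-quinone methide A3 would close by 5-exo oxa-Michael addition. Both partners carry a free 4-hydroxystyryl unit of similar oxidation potential, so homo- and cross-dimers form together, each through several coupling modes, and the catechol of A1 is oxidised to an o-quinone first. The mode needed here is a minor one and the product is racemic. The chosen plan fixes C3a by the position of a formyl group and sets C2 by a reagent.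

**Alternative 2:** Cut C2–C3. A chiral Rh(II) carboxylate would insert the donor/donor carbene from diazo compound A4 into the O-benzylic C–H bond, giving the cis-dihydrobenzofuran A5, which would then be epimerised at C2 by acid. The reaction type is established for 2,3-diaryl-dihydrobenzofurans, but A4 needs a hydrazone at a carbonyl flanked by four ortho substituents and an oxidation to the diazo stage beside a stilbene. The cis product must pass through the p-quinone methide manifold, and the second benzyl ether needs an extra removal step. From 5 this costs at least six operations against two, and it does not ease the C3a regiochemistry.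

**Alternative 3:** No skeletal cut, but dearomatisation: asymmetric hydrogenation of the flat 2,3-diarylbenzofuran A6 to cis-dihydrobenzofuran A7, then C2 epimerisation. The C2=C3 bond is tetrasubstituted, part of an aromatic furan and flanked by two aryl rings and the C4 oxygen. Asymmetric benzofuran hydrogenation is only secure for mono-substituted furan rings. The stilbene would be reduced first, so the styryl group would have to be added afterwards from an ester (at least three more steps). The chosen plan sets trans directly and carries the stilbene throughout.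

Key step: step 11

Assumption: the (1R,4R,5R) enantiomer of isothiocineole 13 (purchasable, or one step from (R)-limonene and sulfur) is written on the premise that its benzylide reacts through the ylide face that turns benzaldehyde into (R,R)-stilbene oxide; if the opposite sense is found, the (1S,4S,5S) sulfide is used and nothing else changes.

## Route

Step 1
Reactants: 1 2,4,6-trihydroxybenzaldehyde
Product: 2 4-formyl-3,5-dihydroxyphenyl trifluoromethanesulfonate
Conditions: PhNTf2 (1.0 equiv), Et3N (1.1 equiv), THF, 0 °C → rt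
Reagents that add atoms: N-phenylbis(trifluoromethanesulfonimide), O=S(=O)(N(c1ccccc1)S(=O)(=O)C(F)(F)F)C(F)(F)F
Why: Phenol O-sulfonylation; the 4-OH is the most acidic (para to CHO) and the only hydroxyl not held by the formyl group, so mono-triflation para to CHO is expected, as with 2,4-dihydroxyaryl carbonyl compounds.

Step 2
Reactants: 3 2-methoxy-4-vinylphenol
Product: 4 tert-butyl (4-ethenyl-2-methoxyphenyl) carbonate
Conditions: Boc2O, DMAP (cat.), MeCN, rt
Reagents that add atoms: di-tert-butyl dicarbonate, CC(C)(C)OC(=O)OC(=O)OC(C)(C)C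
Why: DMAP-catalysed O-acylation of a phenol; the carbonate stops the vinylphenol from polymerising and tolerates Pd/amine conditions.

Step 3
Reactants: 2 4-formyl-3,5-dihydroxyphenyl trifluoromethanesulfonate; 4 tert-butyl (4-ethenyl-2-methoxyphenyl) carbonate
Product: 5 tert-butyl {4-[(E)-2-(4-formyl-3,5-dihydroxyphenyl)ethenyl]-2-methoxyphenyl} carbonate
Conditions: Pd(OAc)2 (cat.), P(o-tol)3, LiCl, Et3N, DMF, 80 °C
Reagents that add atoms: none
Why: Mizoroki–Heck reaction of an aryl triflate activated by the para formyl group; chloride keeps the neutral pathway, so β-arylation and syn β-hydride elimination should give the E-stilbene, and any Boc migration between phenols is made good in step 4.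

Step 4
Reactants: 5 tert-butyl {4-[(E)-2-(4-formyl-3,5-dihydroxyphenyl)ethenyl]-2-methoxyphenyl} carbonate
Product: 6 di-tert-butyl {5-[(E)-2-{4-[(tert-butoxycarbonyl)oxy]-3-methoxyphenyl}ethenyl]-2-formyl-1,3-phenylene} biscarbonate
Conditions: Boc2O (2.5 equiv), DMAP (cat.), iPr2NEt, THF, 0 °C → rt
Reagents that add atoms: di-tert-butyl dicarbonate, CC(C)(C)OC(=O)OC(=O)OC(C)(C)C
Why: DMAP-catalysed O-Boc formation on both chelated phenols; the two ortho carbonates are equivalent by symmetry and are the trigger for o-quinone methide formation in step 11.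

Step 5
Reactants: 7 5-bromobenzene-1,3-diol
Product: 8 1-bromo-3,5-bis[(tert-butyldimethylsilyl)oxy]benzene
Conditions: TBSCl, imidazole, DMF, rt
Reagents that add atoms: tert-butyldimethylsilyl chloride, CC(C)(C)[Si](C)(C)Cl
Why: Standard phenol silylation; aryl silyl ethers meta to the halogen survive Grignard formation.

Step 6
Reactants: 9 3,4-dihydroxybenzaldehyde
Product: 10 3,4-bis[(tert-butyldimethylsilyl)oxy]benzaldehyde
Conditions: TBSCl, imidazole, DMF, rt
Reagents that add atoms: tert-butyldimethylsilyl chloride, CC(C)(C)[Si](C)(C)Cl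
Why: Standard silylation of both catechol hydroxyls.

Step 7
Reactants: 10 3,4-bis[(tert-butyldimethylsilyl)oxy]benzaldehyde
Product: 11 {3,4-bis[(tert-butyldimethylsilyl)oxy]phenyl}methanol
Conditions: NaBH4, MeOH–THF, 0 °C
Reagents that add atoms: none
Why: Borohydride reduction of an aryl aldehyde; aryl silyl ethers tolerate the short, cold reaction.

Step 8
Reactants: 11 {3,4-bis[(tert-butyldimethylsilyl)oxy]phenyl}methanol
Product: 12 4-(bromomethyl)-1,2-bis[(tert-butyldimethylsilyl)oxy]benzene
Conditions: CBr4, PPh3, CH2Cl2, 0 °C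
Reagents that add atoms: carbon tetrabromide, BrC(Br)(Br)Br
Why: Appel bromination under neutral conditions; the electron-rich benzyl bromide is used at once.

Step 9
Reactants: 12 4-(bromomethyl)-1,2-bis[(tert-butyldimethylsilyl)oxy]benzene; 13 (1R,4R,5R)-4,7,7-trimethyl-6-thiabicyclo[3.2.1]octane (isothiocineole)
Product: 14 (1R,4R,5R)-6-{3,4-bis[(tert-butyldimethylsilyl)oxy]benzyl}-4,7,7-trimethyl-6-thiabicyclo[3.2.1]octan-6-ium trifluoromethanesulfonate (benzyl on the sulfur lone pair syn to the one-carbon bridge)
Conditions: LiOTf, CH2Cl2–H2O, rt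
Reagents that add atoms: lithium trifluoromethanesulfonate, [Li+].[O-]S(=O)(=O)C(F)(F)F
Why: S-alkylation of a thioether with a benzylic bromide, driven by exchange of bromide for non-nucleophilic triflate; alkylation on the less hindered lone pair should give one sulfonium diastereomer.

Step 10
Reactants: 8 1-bromo-3,5-bis[(tert-butyldimethylsilyl)oxy]benzene
Product: 15 {3,5-bis[(tert-butyldimethylsilyl)oxy]phenyl}magnesium bromide (titrated THF solution, used directly)
Conditions: Mg turnings (I2), THF, reflux → rt
Reagents that add atoms: magnesium, [Mg]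
Why: Grignard formation from an aryl bromide; the meta silyloxy groups cannot undergo retro-Brook migration to the metalated carbon.

Step 11
Reactants: 6 di-tert-butyl {5-[(E)-2-{4-[(tert-butoxycarbonyl)oxy]-3-methoxyphenyl}ethenyl]-2-formyl-1,3-phenylene} biscarbonate; 15 {3,5-bis[(tert-butyldimethylsilyl)oxy]phenyl}magnesium bromide; 14 the sulfonium triflate
Product: 21 tert-butyl (2S,3S)-2-{3,4-bis[(tert-butyldimethylsilyl)oxy]phenyl}-3-{3,5-bis[(tert-butyldimethylsilyl)oxy]phenyl}-6-[(E)-2-{4-[(tert-butoxycarbonyl)oxy]-3-methoxyphenyl}ethenyl]-2,3-dihydro-1-benzofuran-4-yl carbonate, via magnesium alkoxide 16 (not isolated), via benzylic carbonate phenoxide 17 (not isolated), via o-quinone methide 18 (not isolated), via sulfonium ylide 19 (not isolated), via betaine 20 (not isolated)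
Conditions: 15 (1.0 equiv), THF, −78 °C; then ylide from 14/LiHMDS (THF–CH2Cl2, −78 °C) by cannula, −78 → 0 °C; aq. NH4Cl
Reagents that add atoms: none
Why: Proposed new method: Mechanism: 15 adds only to the formyl group of 6 at −78 °C (16); on warming, one of the two equivalent ortho Boc groups moves from the phenolic to the benzylic oxygen (17) and the freed phenoxide expels tert-butyl carbonate to give the neutral o-quinone methide 18, whose exocyclic carbon is attacked by benzylide 19 (from 14 and LiHMDS) to give betaine 20. Closest known reaction types: anionic Boc-transfer generation of o-quinone methides from o-(Boc-oxy)benzaldehydes and Grignard reagents with capture by a second carbon nucleophile, [4+1] annulation of o-quinone methides with sulfonium ylides to trans-2,3-dihydrobenzofurans, and epoxidation/aziridination with isothiocineole-derived benzylides; only their merger in one flask is new. The furan ring closes from 20 by 5-exo-tet SN2 attack of the phenoxide (the future O1) on the carbon bearing the sulfonium group, which releases 13. C2 is controlled by the reagent: the bicyclic sulfide fixes the ylide conformation and shields one face, and closure inverts that carbon, which under the stated assumption gives 2S. C3 is set in the C–C bond formation, where an open transition state that keeps the two aryl groups anti should lead to the trans (2S,3S) isomer; a minor cis isomer would be (2S,3R), is removed by chromatography and must not be equilibrated. The step needs chemoselectivity (aldehyde before aryl carbonates, secured by −78 °C and one equivalent of 15), a single Boc transfer (the second OBoc stays, protects O4 and keeps 18 neutral and electrophilic) and capture of 18 by 19 ahead of oligomerisation (19 is present before 18 forms). The position of C3a between O1 and O4 is fixed by the formyl carbon of 1 and, by the local symmetry, does not depend on which Boc group moves.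

Step 12
Reactants: 21 the protected dihydrobenzofuran
Product: 22 5-[(2S,3S)-2-(3,4-dihydroxyphenyl)-4-hydroxy-6-[(E)-2-(4-hydroxy-3-methoxyphenyl)ethenyl]-2,3-dihydro-1-benzofuran-3-yl]benzene-1,3-diol (target)
Conditions: K2CO3, MeOH–THF (degassed, Ar), 0 °C → rt; then AcOH
Reagents that add atoms: none
Why: Base-mediated methanolysis cleaves the two aryl tert-butyl carbonates (transesterification) and the four aryl silyl ethers (phenoxide leaving groups) in one operation; ArOMe, the stilbene and C3 are untouched, and reversible opening at C2 through the p-quinone methide can only return the trans isomer.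

## Compound list

1 | 2,4,6-trihydroxybenzaldehyde | O=Cc1c(O)cc(O)cc1O | starting material
2 | 4-formyl-3,5-dihydroxyphenyl trifluoromethanesulfonate | O=Cc1c(O)cc(OS(=O)(=O)C(F)(F)F)cc1O | intermediate
3 | 2-methoxy-4-vinylphenol | COc1cc(C=C)ccc1O | starting material
4 | tert-butyl (4-ethenyl-2-methoxyphenyl) carbonate | COc1cc(C=C)ccc1OC(=O)OC(C)(C)C | intermediate
5 | tert-butyl {4-[(E)-2-(4-formyl-3,5-dihydroxyphenyl)ethenyl]-2-methoxyphenyl} carbonate | COc1cc(/C=C/c2cc(O)c(C=O)c(O)c2)ccc1OC(=O)OC(C)(C)C | intermediate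
6 | di-tert-butyl {5-[(E)-2-{4-[(tert-butoxycarbonyl)oxy]-3-methoxyphenyl}ethenyl]-2-formyl-1,3-phenylene} biscarbonate | COc1cc(/C=C/c2cc(OC(=O)OC(C)(C)C)c(C=O)c(OC(=O)OC(C)(C)C)c2)ccc1OC(=O)OC(C)(C)C | intermediate
7 | 5-bromobenzene-1,3-diol | Oc1cc(O)cc(Br)c1 | starting material
8 | 1-bromo-3,5-bis[(tert-butyldimethylsilyl)oxy]benzene | CC(C)(C)[Si](C)(C)Oc1cc(Br)cc(O[Si](C)(C)C(C)(C)C)c1 | intermediate
9 | 3,4-dihydroxybenzaldehyde | O=Cc1ccc(O)c(O)c1 | starting material
10 | 3,4-bis[(tert-butyldimethylsilyl)oxy]benzaldehyde | O=Cc1ccc(O[Si](C)(C)C(C)(C)C)c(O[Si](C)(C)C(C)(C)C)c1 | intermediate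
11 | {3,4-bis[(tert-butyldimethylsilyl)oxy]phenyl}methanol | OCc1ccc(O[Si](C)(C)C(C)(C)C)c(O[Si](C)(C)C(C)(C)C)c1 | intermediate
12 | 4-(bromomethyl)-1,2-bis[(tert-butyldimethylsilyl)oxy]benzene | BrCc1ccc(O[Si](C)(C)C(C)(C)C)c(O[Si](C)(C)C(C)(C)C)c1 | intermediate
13 | (1R,4R,5R)-4,7,7-trimethyl-6-thiabicyclo[3.2.1]octane (isothiocineole) | C[C@@H]1CC[C@@H]2C[C@H]1SC2(C)C | starting material
14 | (1R,4R,5R)-6-{3,4-bis[(tert-butyldimethylsilyl)oxy]benzyl}-4,7,7-trimethyl-6-thiabicyclo[3.2.1]octan-6-ium trifluoromethanesulfonate | CC(C)(C)[Si](C)(C)Oc1ccc(C[S@@+]2[C@@H]3C[C@@H](CC[C@H]3C)C2(C)C)cc1O[Si](C)(C)C(C)(C)C.[O-]S(=O)(=O)C(F)(F)F | intermediate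
15 | {3,5-bis[(tert-butyldimethylsilyl)oxy]phenyl}magnesium bromide | CC(C)(C)[Si](C)(C)Oc1cc([Mg]Br)cc(O[Si](C)(C)C(C)(C)C)c1 | intermediate
16 | bromomagnesium alkoxide of the diarylmethanol from 6 and 15 (racemic) | COc1cc(/C=C/c2cc(OC(=O)OC(C)(C)C)c(C(O[Mg]Br)c3cc(O[Si](C)(C)C(C)(C)C)cc(O[Si](C)(C)C(C)(C)C)c3)c(OC(=O)OC(C)(C)C)c2)ccc1OC(=O)OC(C)(C)C | intermediate (not isolated)
17 | bromomagnesium phenoxide carrying the benzylic tert-butyl carbonate (after Boc transfer, racemic) | COc1cc(/C=C/c2cc(O[Mg]Br)c(C(OC(=O)OC(C)(C)C)c3cc(O[Si](C)(C)C(C)(C)C)cc(O[Si](C)(C)C(C)(C)C)c3)c(OC(=O)OC(C)(C)C)c2)ccc1OC(=O)OC(C)(C)C | intermediate (not isolated)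
18 | o-quinone methide: tert-butyl {6-[3,5-bis(TBSO)benzylidene]-3-[(E)-2-{4-[(tert-butoxycarbonyl)oxy]-3-methoxyphenyl}ethenyl]-5-oxocyclohexa-1,3-dien-1-yl} carbonate | COc1cc(/C=C/C2=CC(=O)C(=Cc3cc(O[Si](C)(C)C(C)(C)C)cc(O[Si](C)(C)C(C)(C)C)c3)C(OC(=O)OC(C)(C)C)=C2)ccc1OC(=O)OC(C)(C)C | intermediate (not isolated)
19 | sulfonium benzylide from 14 | CC(C)(C)[Si](C)(C)Oc1ccc([CH-][S@@+]2[C@@H]3C[C@@H](CC[C@H]3C)C2(C)C)cc1O[Si](C)(C)C(C)(C)C | intermediate (not isolated)
20 | betaine (phenoxide–sulfonium inner salt; C3 S, sulfonium-bearing carbon R) | COc1cc(/C=C/c2cc([O-])c([C@H](c3cc(O[Si](C)(C)C(C)(C)C)cc(O[Si](C)(C)C(C)(C)C)c3)[C@H](c3ccc(O[Si](C)(C)C(C)(C)C)c(O[Si](C)(C)C(C)(C)C)c3)[S@@+]3[C@@H]4C[C@@H](CC[C@H]4C)C3(C)C)c(OC(=O)OC(C)(C)C)c2)ccc1OC(=O)OC(C)(C)C | intermediate (not isolated)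
21 | tert-butyl (2S,3S)-2-{3,4-bis[(tert-butyldimethylsilyl)oxy]phenyl}-3-{3,5-bis[(tert-butyldimethylsilyl)oxy]phenyl}-6-[(E)-2-{4-[(tert-butoxycarbonyl)oxy]-3-methoxyphenyl}ethenyl]-2,3-dihydro-1-benzofuran-4-yl carbonate | COc1cc(/C=C/c2cc(OC(=O)OC(C)(C)C)c3c(c2)O[C@H](c2ccc(O[Si](C)(C)C(C)(C)C)c(O[Si](C)(C)C(C)(C)C)c2)[C@H]3c2cc(O[Si](C)(C)C(C)(C)C)cc(O[Si](C)(C)C(C)(C)C)c2)ccc1OC(=O)OC(C)(C)C | intermediate
22 | 5-[(2S,3S)-2-(3,4-dihydroxyphenyl)-4-hydroxy-6-[(E)-2-(4-hydroxy-3-methoxyphenyl)ethenyl]-2,3-dihydro-1-benzofuran-3-yl]benzene-1,3-diol | COc1cc(/C=C/c2cc(O)c3c(c2)O[C@H](c2ccc(O)c(O)c2)[C@H]3c2cc(O)cc(O)c2)ccc1O | target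

## Step count and risks

Total step count: 12. Longest linear sequence: 6 steps (steps 6, 7, 8, 9, 11, 12; from 9 to 22).

**Step 11 (key step, Proposed new method).** The most likely failure is a mismatch of rates. Ylide 19 may be consumed before 18 has formed on warming, by carboxylation with the tert-butyl carbonate that is expelled, by acyl transfer from the aryl carbonates, or by thermal decay; 18 then oligomerises. Two further failures are possible: poor facial selectivity in the C3–C2 bond formation, seen as the cis (2S,3R) isomer, and β-elimination from betaine 20 in place of ring closure. Fallback with known chemistry, setting out from 6 and 15 and returning at 21: the Grignard addition and Boc transfer are run as before, but 18 is intercepted by sodium 4-methylbenzenesulfinate (DMF co-solvent, −78 °C → rt). After acidic work-up this gives the bench-stable o-quinone methide precursor tert-butyl {2-[{3,5-bis[(tert-butyldimethylsilyl)oxy]phenyl}(4-methylbenzenesulfonyl)methyl]-5-[(E)-2-{4-[(tert-butoxycarbonyl)oxy]-3-methoxyphenyl}ethenyl]-3-hydroxyphenyl} carbonate F1. F1, 14 and Cs2CO3 in CH2Cl2 (0 °C → rt) then regenerate 18 by loss of sulfinate while 19 is formed at low stationary concentration. These are the usual conditions of the sulfone-based [4+1] annulation, and 21 results.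

**Step 1.** Site selectivity may be lost: of the two ortho hydroxyls only one can hydrogen-bond to the formyl oxygen at a time, so ortho-triflation and bis-triflation can compete. Fallback, leaving 1 aside, setting out from 4 and returning at 5: commercial 4-bromo-2,6-dimethoxybenzaldehyde F2, in which the halogen is already para to the formyl group, is demethylated at both ortho positions (BBr3, CH2Cl2, −78 → 0 °C) to 4-bromo-2,6-dihydroxybenzaldehyde F3. F3 takes the place of 2 in the Mizoroki–Heck reaction with 4 and gives 5.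

**Step 3.** Migratory insertion may go the wrong way (α-arylation to a 1,1-diarylethene, favoured by a cationic aryl-Pd triflate and an electron-rich styrene), and Boc groups may be lost or shifted under hot amine. Fallback, setting out from 2 and 4 and returning at 5: cross-metathesis of 4 with vinylboronic acid pinacol ester (Ru alkylidene, CH2Cl2, 40 °C) gives tert-butyl {2-methoxy-4-[(E)-2-(4,4,5,5-tetramethyl-1,3,2-dioxaborolan-2-yl)ethenyl]phenyl} carbonate F4. Suzuki–Miyaura coupling of F4 with 2 (Pd(dppf)Cl2, K3PO4, dioxane) gives 5 with the position and geometry of the double bond fixed in the boronate.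

**Step 12.** The polyphenoxides formed in basic methanol may be oxidised (catecholate to o-quinone), and methoxide may capture the p-quinone methide that forms by reversible opening of the C2–O1 bond. Fallback, setting out from 21 and returning at 22: unmasking in two stages without free phenoxides. Buffered fluoride (Et3N·3HF, THF) removes the four silyl ethers and gives tert-butyl (2S,3S)-6-[(E)-2-{4-[(tert-butoxycarbonyl)oxy]-3-methoxyphenyl}ethenyl]-2-(3,4-dihydroxyphenyl)-3-(3,5-dihydroxyphenyl)-2,3-dihydro-1-benzofuran-4-yl carbonate F5. The two aryl carbonates are then cleaved by brief aminolysis (pyrrolidine, MeCN, 0 °C, Ar).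

## Further compounds

F1 | step 11 | tert-butyl {2-[{3,5-bis[(tert-butyldimethylsilyl)oxy]phenyl}(4-methylbenzenesulfonyl)methyl]-5-[(E)-2-{4-[(tert-butoxycarbonyl)oxy]-3-methoxyphenyl}ethenyl]-3-hydroxyphenyl} carbonate (racemic) | COc1cc(/C=C/c2cc(O)c(C(c3cc(O[Si](C)(C)C(C)(C)C)cc(O[Si](C)(C)C(C)(C)C)c3)S(=O)(=O)c3ccc(C)cc3)c(OC(=O)OC(C)(C)C)c2)ccc1OC(=O)OC(C)(C)C
F2 | step 1 | 4-bromo-2,6-dimethoxybenzaldehyde | COc1cc(Br)cc(OC)c1C=O
F3 | step 1 | 4-bromo-2,6-dihydroxybenzaldehyde | O=Cc1c(O)cc(Br)cc1O
F4 | step 3 | tert-butyl {2-methoxy-4-[(E)-2-(4,4,5,5-tetramethyl-1,3,2-dioxaborolan-2-yl)ethenyl]phenyl} carbonate | COc1cc(/C=C/B2OC(C)(C)C(C)(C)O2)ccc1OC(=O)OC(C)(C)C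
F5 | step 12 | tert-butyl (2S,3S)-6-[(E)-2-{4-[(tert-butoxycarbonyl)oxy]-3-methoxyphenyl}ethenyl]-2-(3,4-dihydroxyphenyl)-3-(3,5-dihydroxyphenyl)-2,3-dihydro-1-benzofuran-4-yl carbonate | COc1cc(/C=C/c2cc(OC(=O)OC(C)(C)C)c3c(c2)O[C@H](c2ccc(O)c(O)c2)[C@H]3c2cc(O)cc(O)c2)ccc1OC(=O)OC(C)(C)C
A1 | alternative 1 | piceatannol, 4-[(E)-2-(3,5-dihydroxyphenyl)ethenyl]benzene-1,2-diol | Oc1cc(O)cc(/C=C/c2ccc(O)c(O)c2)c1
A2 | alternative 1 | isorhapontigenin, 5-[(E)-2-(4-hydroxy-3-methoxyphenyl)ethenyl]benzene-1,3-diol | COc1cc(/C=C/c2cc(O)cc(O)c2)ccc1O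
A3 | alternative 1 | p-quinone methide of the cross-coupled dimer (racemic) | O=C1C(O)=CC(=CC(c2cc(O)cc(O)c2)c2c(O)cc(/C=C/c3ccc(O)c(OC)c3)cc2O)C=C1
A4 | alternative 2 | {2,6-bis({3,4-bis[(tert-butyldimethylsilyl)oxy]benzyl}oxy)-4-[(E)-2-{4-[(tert-butyldimethylsilyl)oxy]-3-methoxyphenyl}ethenyl]phenyl}{3,5-bis[(tert-butyldimethylsilyl)oxy]phenyl}diazomethane | [N-]=[N+]=C(c1cc(O[Si](C)(C)C(C)(C)C)cc(O[Si](C)(C)C(C)(C)C)c1)c1c(OCc2ccc(O[Si](C)(C)C(C)(C)C)c(O[Si](C)(C)C(C)(C)C)c2)cc(/C=C/c2ccc(O[Si](C)(C)C(C)(C)C)c(OC)c2)cc1OCc1ccc(O[Si](C)(C)C(C)(C)C)c(O[Si](C)(C)C(C)(C)C)c1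
A5 | alternative 2 | (2R,3S)-cis-4-({3,4-bis[(tert-butyldimethylsilyl)oxy]benzyl}oxy)-2-{3,4-bis[(tert-butyldimethylsilyl)oxy]phenyl}-3-{3,5-bis[(tert-butyldimethylsilyl)oxy]phenyl}-6-[(E)-2-{4-[(tert-butyldimethylsilyl)oxy]-3-methoxyphenyl}ethenyl]-2,3-dihydro-1-benzofuran | COc1cc(/C=C/c2cc(OCc3ccc(O[Si](C)(C)C(C)(C)C)c(O[Si](C)(C)C(C)(C)C)c3)c3c(c2)O[C@@H](c2ccc(O[Si](C)(C)C(C)(C)C)c(O[Si](C)(C)C(C)(C)C)c2)[C@H]3c2cc(O[Si](C)(C)C(C)(C)C)cc(O[Si](C)(C)C(C)(C)C)c2)ccc1O[Si](C)(C)C(C)(C)C
A6 | alternative 3 | methyl 2-{3,4-bis[(tert-butyldimethylsilyl)oxy]phenyl}-3-{3,5-bis[(tert-butyldimethylsilyl)oxy]phenyl}-4-[(tert-butyldimethylsilyl)oxy]-1-benzofuran-6-carboxylate | COC(=O)c1cc(O[Si](C)(C)C(C)(C)C)c2c(c1)oc(-c1ccc(O[Si](C)(C)C(C)(C)C)c(O[Si](C)(C)C(C)(C)C)c1)c2-c1cc(O[Si](C)(C)C(C)(C)C)cc(O[Si](C)(C)C(C)(C)C)c1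
A7 | alternative 3 | methyl (2R,3S)-cis-2-{3,4-bis[(tert-butyldimethylsilyl)oxy]phenyl}-3-{3,5-bis[(tert-butyldimethylsilyl)oxy]phenyl}-4-[(tert-butyldimethylsilyl)oxy]-2,3-dihydro-1-benzofuran-6-carboxylate | COC(=O)c1cc(O[Si](C)(C)C(C)(C)C)c2c(c1)O[C@@H](c1ccc(O[Si](C)(C)C(C)(C)C)c(O[Si](C)(C)C(C)(C)C)c1)[C@H]2c1cc(O[Si](C)(C)C(C)(C)C)cc(O[Si](C)(C)C(C)(C)C)c1
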